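- I had 4 questions about the alder flask; they stand below with the charges and the earlier readings.

| flask | starting complex | incoming ligand | scavenger | remark | time |
|---|---|---|---|---|---|
| alder | 0.20 M | 1.3 equiv | 0.50 equiv | the very flask that is asked about, followed so far |  |
| ash | 0.20 M | 1.3 equiv | 0.25 equiv | run made earlier |  |
| flask | 0.20 M | 1.30 equiv | 0.500 equiv |  | 50 min |

| run | time / min | complex with two exchanged / % | complex with one exchanged / % | starting complex / % |
|---|---|---|---|---|
| alder | 0.667 | 10.2 | 16.3 | 44.0 |
| alder | 1.00 | 12.3 | 16.6 | 35.9 |
| alder | 2.00 | 15.2 | 14.3 | 18.5 |
| alder | 3.00 | 16.2 | 11.7 | 12.7 |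
| alder | 6.00 | 14.7 | 8.5 | 9.2 |
| alder | 10.0 | 14.0 | 8.0 | 8.5 |
| ash | 0.667 | 9.7 | 16.5 | 39.3 |
| ash | 1.33 | 12.6 | 14.1 | 21.6 |
| ash | 4.00 | 12.8 | 7.9 | 7.7 |
| ash | 8.00 | 11.6 | 4.7 | 5.9 |
| ash | 20.0 | 9.2 | 4.8 | 6.0 |
| ash | 50.0 | 8.3 | 3.2 | 6.9 |

(standard deviation of a reading: 0.5 percentage points)

- the moment within 50 min at which there is most complex with two exchanged
- the amount of complex with two exchanged, in percent of the starting complex charged, at that time
- earliest time at which at least nineteen twentieths of that best amount are there, in min
- latest time at which they still are, in min

- leaving ligand is meant together with its idle adduct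
- on the list of suspects stand: complex with two exchanged + incoming ligand -> leaving ligand + complex with three exchanged; complex with one exchanged + incoming ligand -> leaving ligand + complex with two exchanged; complex with three exchanged + incoming ligand <-> leaving ligand + complex with four exchanged; leaving ligand + starting complex <-> idle adduct; starting complex + incoming ligand -> leaving ligand + complex with one exchanged; scavenger + leaving ligand -> scavenged by-product

- I kept a ledger of the incoming ligand, the limiting reagent, because each exchange costs one incoming ligand and alder was charged less than the 4 per starting complex that full exchange needs.
- I called the exchange budget the incoming ligand charged per starting complex, 1.30 equiv in alder.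
- Complex with one exchanged costs one unit of the budget and complex with two exchanged costs two, while starting complex and idle adduct cost nothing.
- What the two read entries do not cover is the remainder, which is either in more highly exchanged complexes or still unused.
- In alder at 3.00 min the remainder was 0.859 equiv, and at 10.0 min it was 0.940 equiv, so payments were passing beyond complex with two exchanged.
- My own reckoning went no further than the readings: in alder, complex with two exchanged read 15.2 % at 2.00 min, 16.2 % at 3.00 min and 14.7 % at 6.00 min, each good to 0.5 percentage points, so I expected the peak near 3.00 min.
- The forecast read the runs as “a fast serial exchange that stalls once the incoming ligand is nearly used up”, and gave 16.3 % at 3.2 min, with the window from 2.2 min to 4.7 min.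
- The flask gave 15.8 % at 2.41 min, with the window from 1.49 min to 5.12 min, so it opened earlier than the forecast said.

    complex with two exchanged + incoming ligand → leaving ligand + complex with three exchanged (k = 6.40 /M/min)
    complex with one exchanged + incoming ligand → leaving ligand + complex with two exchanged (k = 8.10 /M/min)
    complex with three exchanged + incoming ligand ⇌ leaving ligand + complex with four exchanged (K = 3.30, k = 10.0 /M/min)
    leaving ligand + starting complex ⇌ idle adduct, settled at all times (K = 74.0 /M)
    starting complex + incoming ligand → leaving ligand + complex with one exchanged (k = 3.30 /M/min)
    scavenger + leaving ligand → scavenged by-product (k = 200 /M/min)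

- The half-life of complex with two exchanged by its onward exchange, with concentrations as charged, was 0.42 min, short against 50 min, yet at 0.482 min it was being made 2.86 times faster than it was used up. At 2.41 min the ledger of the flask showed 1.07 equiv paid and 0.233 equiv unused, out of 1.30 equiv. At 50.0 min its remainder was 0.996 equiv, whereas a neighbour flask, alike except for its 0.780 equiv of incoming ligand, had a remainder of 0.308 equiv and held 14.9 % of complex with two exchanged.

Readings and results come from a simulation with made-up constants; scatter was added.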